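(The runs were computed from invented constants, and the scatter is random.)

Summer is the flask to plan around, as it is the warmest of the three recipes and may use up Z well before its dosing of X ends.

all flasks: Z 0.25 M
- alder: G 0.25 M; X 0.12 M (fed, over 4.0 h); temperature −20 °C; run made earlier
- larch: G 0.25 M; X 0.50 M (fed, over 4.0 h); temperature 0 °C; run made earlier
- dawn: G 0.250 M; X 0.250 M (fed, over 4.0 h); temperature −15 °C; time 4.0 h
- summer: G 0.250 M; X 0.250 M (fed, over 4.0 h); temperature 15 °C; time 4.0 h
- noon: G 0.250 M; X 0.250 M (fed, over 4.0 h); temperature 0 °C; time 4.0 h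

alder run (percent of the Z charged)

| time / h | D / % | Z / % |
|---|---|---|
| 0.133 | 4.2 | 96.5 |
| 0.333 | 9.4 | 90.9 |
| 0.667 | 16.6 | 81.7 |
| 1.00 | 23.0 | 75.0 |
| 1.33 | 28.3 | 69.0 |
| 2.00 | 36.6 | 58.4 |
| 2.50 | 41.2 | 51.4 |

larch run (percent of the Z charged)

| time / min | D / % | Z / % |
|---|---|---|
| 10.0 | 19.1 | 79.1 |
| 20.0 | 30.9 | 63.3 |
| 30.0 | 39.4 | 51.0 |
| 40.0 | 44.7 | 41.3 |
| 60.0 | 51.0 | 26.6 |
| 80.0 | 54.3 | 16.9 |

(readings scatter by 0.3 percentage points)

* the flask that comes out highest in amount of D, in percent of the Z charged, or "all alike" when all lie within 1.5 percentage points (dawn / summer / noon / all alike)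
* D at the end, in percent of the Z charged, dawn
* D at the end, in percent of the Z charged, summer
* D at the end, in percent of the Z charged, noon



We replace each Z curve by its mean first-order constant, an empirical mean taken from the start to the last reading. This gives 0.266 h⁻¹ for alder and 1.33 h⁻¹ for larch. The larch mean misses the reading at 10.0 min by 0.97 percentage points, which is small enough for planning. Taking ln k as straight in temperature through the two runs, we reckon 4.46 h⁻¹ for summer and 0.398 h⁻¹ for dawn, while for noon we take the larch value, though larch is charged 0.50 M of X and noon 0.250 M. At its constant, summer's Z falls to 1.00% of its charge in 1.03 h; we carry this as the clearing time, the time for Z to reach that mark. Noon's clearing time is 3.45 h and dawn's is 11.6 h, so at 4.0 h noon is just past its mark and dawn is far short of it.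

Summer would stand 2.97 h past its mark. Neither earlier run shows that stretch, because the lowest Z read is 16.9%. So we keep the three recipes as charged, but we also sample summer at 2.00 h rather than trust the end reading by itself.

The forecast gave 54.5% for dawn, 80% for summer and 71% for noon, and named summer as highest, on this ground: “Warm flasks convert Z before X builds up”.

The flasks gave 53.2% for dawn, 23.4% for summer and 60.5% for noon, so noon came out highest.

    Z + G → D (k = 0.00156 L mol⁻¹ s⁻¹, Ea = 44.0 kJ mol⁻¹)
    X + G → E (k = 0.00174 L mol⁻¹ s⁻¹, Ea = 48.0 kJ mol⁻¹)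
    Z + X → Q (k = 0.00447 L mol⁻¹ s⁻¹, Ea = 67.0 kJ mol⁻¹)
    D → L (k = 9.02 × 10⁻⁶ s⁻¹, Ea = 100 kJ mol⁻¹)
    (constants at 0 °C)

Against the reckoned clearing time of 1.03 h, summer read Z at 0.932% and D at 44.5% at 2.00 h, so the mark had been passed by then. By 4.0 h D had fallen to about half of that reading. The neighbouring flask is the summer flask read later, at 6.0 h, which is 4.97 h past the reckoned mark. One more step at the same ratio gives 12.3% of D. At that reading the neighbour holds Z at 0%, L at 64.7% and D at 12.3%.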